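**Plan**

1. Retrosynthesis: the ring C ether bonds O1–C2 and O1''–C2'' are opened first (oxa-Michael). Each ring A is then removed by cutting O1–C8a and C4–C4a (likewise O1''–C8a'' and C4''–C4a''), which leaves a dibenzylidenesuccinic acid. Its two C=C bonds lead back to two aldehydes and diethyl succinate, whose central bond is C3–C3''.
2. Enabling feature: each ring A is fused to its ring C through two adjacent carbons, C8a carrying O1 and C4a carrying the C4 carbonyl, with a further oxygen on C5 beside C4a. An aryne with an alkoxy group next to the triple bond gives exactly this pattern when it inserts into a carboxyl group (doubly primed atoms: the 4-hydroxyphenyl half).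
3. Forward: the succinate chain receives the two arylidene arms, both rings A are attached in one operation with no ring formed, the two rings C then close one after the other, and five benzyl ethers are removed last.
4. Stereochemistry: C2 and C2'' (both S) come from a chiral amine–thiourea catalyst in the two ring closures. C3 and C3'' (both R) follow by equilibration to the 2,3-trans arrangement in each ring C.

Key step: step 7

Assumptions: 3,5-bis(benzyloxy)phenol is taken as a purchasable material. The quinidine-derived catalyst is assumed to give the 2S series; if the sense is opposite, the quinine-derived pseudoenantiomer replaces it with nothing else changed. Intermediates 16 and 18 are drawn for reaction at the 4-methoxyphenyl half first; the other order leads to the same products.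

**Step 1**
Reactants: 1 diethyl succinate; 2 4-methoxybenzaldehyde
Product: 4 (E)-3-(ethoxycarbonyl)-4-(4-methoxyphenyl)but-3-enoic acid, via paraconate lactone 3 (not isolated)
Conditions: KOtBu, t-BuOH, reflux; then aq. HCl
Reagents that add atoms: none
Why: Stobbe condensation, in which the succinate enolate adds to the aldehyde, the alkoxide lactonises onto the distal ester (3) and base-induced E1cB opening should give the half-ester with the aryl group trans to the retained ester (E).

**Step 2**
Reactants: 4 (E)-3-(ethoxycarbonyl)-4-(4-methoxyphenyl)but-3-enoic acid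
Product: 5 diethyl (E)-2-(4-methoxybenzylidene)succinate
Conditions: EtOH, H2SO4 (cat.), reflux
Reagents that add atoms: ethanol, CCO
Why: Fischer esterification of the saturated carboxyl group restores the second enolisable ester needed for another Stobbe condensation and should leave the conjugated ester and the E alkene unchanged.

**Step 3**
Reactants: 5 diethyl (E)-2-(4-methoxybenzylidene)succinate; 6 4-(benzyloxy)benzaldehyde
Product: 9 (2E,3E)-2-[4-(benzyloxy)benzylidene]-3-(4-methoxybenzylidene)succinic acid, via Stobbe lactone 7 (not isolated), via half-ester 8 (not isolated)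
Conditions: KOtBu, t-BuOH, reflux; then KOH, EtOH/H2O, reflux; then aq. HCl; crystallisation
Reagents that add atoms: potassium hydroxide, [K+].[OH-]
Why: A second Stobbe condensation at the remaining methylene is the standard entry to unsymmetrical (E,E)-bis(arylidene)succinates of the fulgide type, and saponification of the crude half-ester should give the diacid, whose E,E isomer is expected to be purified by crystallisation.

**Step 4**
Reactants: 10 3,5-bis(benzyloxy)phenol
Product: 11 3,5-bis(benzyloxy)-2-bromophenol
Conditions: NBS, CH2Cl2, −78 °C to rt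
Reagents that add atoms: N-bromosuccinimide, O=C1CCC(=O)N1Br
Why: Electrophilic aromatic bromination with NBS at low temperature in a non-polar solvent is expected to go ortho to the free hydroxyl, the position between the two benzyloxy groups being more shielded.

**Step 5**
Reactants: 11 3,5-bis(benzyloxy)-2-bromophenol
Product: 12 [3,5-bis(benzyloxy)-2-bromophenoxy]trimethylsilane
Conditions: (Me3Si)2NH, THF, 70 °C; volatiles removed, used crude
Reagents that add atoms: hexamethyldisilazane, C[Si](C)(C)N[Si](C)(C)C
Why: O-silylation of a phenol with hexamethyldisilazane releases only ammonia and places the silyl group for the migration that follows.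

**Step 6**
Reactants: 12 [3,5-bis(benzyloxy)-2-bromophenoxy]trimethylsilane
Product: 14 3,5-bis(benzyloxy)-2-(trimethylsilyl)phenyl trifluoromethanesulfonate, via lithium phenoxide 13 (not isolated)
Conditions: n-BuLi, THF, −100 °C; then Tf2O, −100 to −80 °C
Reagents that add atoms: trifluoromethanesulfonic anhydride, O=S(=O)(OS(=O)(=O)C(F)(F)F)C(F)(F)F
Why: Bromine–lithium exchange at −100 °C should outrun benzylic deprotonation, the aryllithium undergoes retro-Brook (O-to-C) silyl migration to phenoxide 13, and triflation of 13 gives the ortho-silylaryl triflate.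

**Step 7**
Reactants: 9 (2E,3E)-2-[4-(benzyloxy)benzylidene]-3-(4-methoxybenzylidene)succinic acid; 14 3,5-bis(benzyloxy)-2-(trimethylsilyl)phenyl trifluoromethanesulfonate
Product: 17 (2E,3E)-1,4-bis[2,4-bis(benzyloxy)-6-hydroxyphenyl]-2-[4-(benzyloxy)benzylidene]-3-(4-methoxybenzylidene)butane-1,4-dione, via aryne 15 (not isolated), via mono-insertion keto acid 16 (not isolated)
Conditions: 14 (2.4 equiv), CsF (8 equiv), THF, 125 °C, sealed tube; aq. NH4Cl
Reagents that add atoms: none
Why: Fluoride removes the silyl group of 14 and triflate departs to release aryne 15; a caesium carboxylate of 9 adds through oxygen to the aryne carbon remote from the flanking benzyloxy group (future C8a or C8a''), the aryl anion formed beside that benzyloxy group (future C4a or C4a'') attacks the new ester carbonyl through a four-membered alkoxide that collapses to ketone and phenoxide, and the sequence repeats at the second carboxyl group via 16. The closest known reaction is the fluoride-mediated insertion of arynes into the C–O bond of carboxylic acids with acyl migration to ortho-hydroxyaryl ketones, established for cinnamic-type acids, and the regiochemistry follows the general rule for nucleophilic addition to 3-alkoxyarynes. No ring closes and no stereocentre is created: four bonds form (O1–C8a, C4–C4a, O1''–C8a'', C4''–C4a'') and the E,E diene is carried through. The selectivity needed is regiochemical, and it is secured by the benzyloxy group at C3 of the aryne, whose inductive pull and distortion of the triple bond direct the nucleophile to C1 and leave the negative charge at C2 beside oxygen, so that each ketone ends between a benzyloxy group and the new phenol. Excess CsF keeps both carboxyl groups as carboxylates and the high temperature should favour the intramolecular acyl shift over protonation of the aryl anion; the chelated, delocalised 2-acylphenoxide is a poor Michael donor and a poor aryne trap in THF, so the crowded α-substituted enones are expected to stay open when the excess of 14 is kept small.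

**Step 8**
Reactants: 17 (2E,3E)-1,4-bis[2,4-bis(benzyloxy)-6-hydroxyphenyl]-2-[4-(benzyloxy)benzylidene]-3-(4-methoxybenzylidene)butane-1,4-dione
Product: 19 (2S,3R,2''S,3''R)-5,7,5'',7''-tetrakis(benzyloxy)-2''-[4-(benzyloxy)phenyl]-2-(4-methoxyphenyl)-3,3''-bichromane-4,4''-dione, via mono-cyclised flavanone 18 (not isolated)
Conditions: quinidine-derived bifunctional thiourea (9-amino-9-deoxy-epi-quinidine N'-[3,5-bis(trifluoromethyl)phenyl]thiourea, 20 mol %), toluene, 25 °C
Reagents that add atoms: none
Why: Proposed new method: the quinuclidine nitrogen of the catalyst acts as general base on the chelated phenol while the thiourea hydrogen-bonds the enone carbonyl, so the phenoxide should add 6-endo-trig to one face of the β-carbon and fix C2 (and, in the second closure via 18, C2'') as S; the extended enolate is then protonated at C3 (C3''), and this acidic centre beside the ketone should equilibrate under the amine to the 2,3-trans (3R, 3''R) arrangement; the closest known reaction type is the cinchona amine–thiourea-catalysed enantioselective oxa-Michael cyclisation of 2'-hydroxychalcones to flavanones, not yet shown for α,α'-linked bis-chalcones that lack an activating ester.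

**Step 9**
Reactants: 19 (2S,3R,2''S,3''R)-5,7,5'',7''-tetrakis(benzyloxy)-2''-[4-(benzyloxy)phenyl]-2-(4-methoxyphenyl)-3,3''-bichromane-4,4''-dione
Product: 20 (2S,3R,2''S,3''R)-5,7,5'',7''-tetrahydroxy-2''-(4-hydroxyphenyl)-2-(4-methoxyphenyl)-3,3''-bichromane-4,4''-dione
Conditions: H2 (1 atm), Pd/C (10 %), EtOAc/MeOH, 25 °C
Reagents that add atoms: none
Why: Hydrogenolysis of aryl benzyl ethers over Pd/C at ambient pressure is the usual last step of flavanone syntheses and, being neutral, should leave the aryl methyl ether, both ketones and the four stereocentres untouched.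

**Compound list**

1 | diethyl succinate | CCOC(=O)CCC(=O)OCC | starting material
2 | 4-methoxybenzaldehyde | COc1ccc(C=O)cc1 | starting material
3 | ethyl 2-(4-methoxyphenyl)-5-oxotetrahydrofuran-3-carboxylate (paraconate lactone, racemic diastereomer mixture, not isolated) | CCOC(=O)C1CC(=O)OC1c1ccc(OC)cc1 | intermediate
4 | (E)-3-(ethoxycarbonyl)-4-(4-methoxyphenyl)but-3-enoic acid | CCOC(=O)/C(CC(=O)O)=C/c1ccc(OC)cc1 | intermediate
5 | diethyl (E)-2-(4-methoxybenzylidene)succinate | CCOC(=O)/C(CC(=O)OCC)=C/c1ccc(OC)cc1 | intermediate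
6 | 4-(benzyloxy)benzaldehyde | O=Cc1ccc(OCc2ccccc2)cc1 | starting material
7 | ethyl 2-[4-(benzyloxy)phenyl]-4-[(E)-4-methoxybenzylidene]-5-oxotetrahydrofuran-3-carboxylate (Stobbe lactone, racemic diastereomer mixture, not isolated) | CCOC(=O)C1C(c2ccc(OCc3ccccc3)cc2)OC(=O)/C1=C/c1ccc(OC)cc1 | intermediate
8 | (2E,3E)-4-[4-(benzyloxy)phenyl]-3-(ethoxycarbonyl)-2-(4-methoxybenzylidene)but-3-enoic acid (half-ester, not isolated) | COc1ccc(/C=C(C(=O)O)\C(C(=O)OCC)=C/c2ccc(OCc3ccccc3)cc2)cc1 | intermediate
9 | (2E,3E)-2-[4-(benzyloxy)benzylidene]-3-(4-methoxybenzylidene)succinic acid | COc1ccc(/C=C(C(=O)O)\C(C(=O)O)=C/c2ccc(OCc3ccccc3)cc2)cc1 | intermediate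
10 | 3,5-bis(benzyloxy)phenol | Oc1cc(OCc2ccccc2)cc(OCc2ccccc2)c1 | starting material
11 | 3,5-bis(benzyloxy)-2-bromophenol | Oc1cc(OCc2ccccc2)cc(OCc2ccccc2)c1Br | intermediate
12 | [3,5-bis(benzyloxy)-2-bromophenoxy]trimethylsilane | C[Si](C)(C)Oc1cc(OCc2ccccc2)cc(OCc2ccccc2)c1Br | intermediate
13 | lithium 3,5-bis(benzyloxy)-2-(trimethylsilyl)phenoxide (not isolated) | [Li+].[O-]c1cc(OCc2ccccc2)cc(OCc2ccccc2)c1[Si](C)(C)C | intermediate
14 | 3,5-bis(benzyloxy)-2-(trimethylsilyl)phenyl trifluoromethanesulfonate | C[Si](C)(C)c1c(OCc2ccccc2)cc(OCc2ccccc2)cc1OS(=O)(=O)C(F)(F)F | intermediate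
15 | 3,5-bis(benzyloxy)benzyne (1,2-didehydro-3,5-bis(benzyloxy)benzene, not isolated) | C1#CC(OCc2ccccc2)=CC(OCc2ccccc2)=C1 | intermediate
16 | (2E,3E)-2-[4-(benzyloxy)benzylidene]-3-[2,4-bis(benzyloxy)-6-hydroxybenzoyl]-4-(4-methoxyphenyl)but-3-enoic acid (not isolated) | COc1ccc(/C=C(C(=O)c2c(O)cc(OCc3ccccc3)cc2OCc2ccccc2)\C(C(=O)O)=C/c2ccc(OCc3ccccc3)cc2)cc1 | intermediate
17 | (2E,3E)-1,4-bis[2,4-bis(benzyloxy)-6-hydroxyphenyl]-2-[4-(benzyloxy)benzylidene]-3-(4-methoxybenzylidene)butane-1,4-dione | COc1ccc(/C=C(C(=O)c2c(O)cc(OCc3ccccc3)cc2OCc2ccccc2)\C(C(=O)c2c(O)cc(OCc3ccccc3)cc2OCc2ccccc2)=C/c2ccc(OCc3ccccc3)cc2)cc1 | intermediate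
18 | (2S,3R)-5,7-bis(benzyloxy)-3-{(E)-1-[2,4-bis(benzyloxy)-6-hydroxybenzoyl]-2-[4-(benzyloxy)phenyl]vinyl}-2-(4-methoxyphenyl)chroman-4-one (not isolated) | COc1ccc([C@H]2Oc3cc(OCc4ccccc4)cc(OCc4ccccc4)c3C(=O)[C@@H]2\C(C(=O)c2c(O)cc(OCc3ccccc3)cc2OCc2ccccc2)=C/c2ccc(OCc3ccccc3)cc2)cc1 | intermediate
19 | (2S,3R,2''S,3''R)-5,7,5'',7''-tetrakis(benzyloxy)-2''-[4-(benzyloxy)phenyl]-2-(4-methoxyphenyl)-3,3''-bichromane-4,4''-dione | COc1ccc([C@H]2Oc3cc(OCc4ccccc4)cc(OCc4ccccc4)c3C(=O)[C@@H]2[C@H]2C(=O)c3c(OCc4ccccc4)cc(OCc4ccccc4)cc3O[C@@H]2c2ccc(OCc3ccccc3)cc2)cc1 | intermediate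
20 | (2S,3R,2''S,3''R)-5,7,5'',7''-tetrahydroxy-2''-(4-hydroxyphenyl)-2-(4-methoxyphenyl)-3,3''-bichromane-4,4''-dione | COc1ccc([C@H]2Oc3cc(O)cc(O)c3C(=O)[C@@H]2[C@H]2C(=O)c3c(O)cc(O)cc3O[C@@H]2c2ccc(O)cc2)cc1 | target

**Step count**

Total: 9 steps. Longest linear sequence: 6 steps (steps 1, 2, 3, 7, 8, 9; the aryne branch, steps 4, 5, 6 and then 7, 8, 9, is equally long).

**Steps most likely to fail**

Step 8 (proposed new method). Facial control by the catalyst may be weak or mismatched in one of the two closures. Uncatalysed closure may compete. The extended enolate may be protonated at the remote benzylic carbon instead of C3. Fallback with known chemistry: starting from 17, the classical base-mediated chalcone-to-flavanone isomerisation (NaOAc, EtOH, reflux) with trans equilibration should give racemic material. This is 19 together with its enantiomer (2R,3S,2''R,3''S)-5,7,5'',7''-tetrakis(benzyloxy)-2''-[4-(benzyloxy)phenyl]-2-(4-methoxyphenyl)-3,3''-bichromane-4,4''-dione F1. The racemic unlike diastereomer (2S,3R,2''R,3''S)-5,7,5'',7''-tetrakis(benzyloxy)-2''-[4-(benzyloxy)phenyl]-2-(4-methoxyphenyl)-3,3''-bichromane-4,4''-dione F2 forms alongside and is removed on silica. The racemate is then resolved by preparative HPLC on a chiral stationary phase (amylose tris(3,5-dimethylphenylcarbamate)), the enantiomers being assigned by circular dichroism. The route is rejoined at 19.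

Step 7. The aryl anion may be protonated before acyl transfer, so that the sequence stops at aryl esters. Surplus aryne may arylate the newly formed phenoxide. Ring C may close without catalyst in the hot fluoride medium, which would remove catalyst control in step 8. Fallback: starting from 9 and 11, the diacid is converted with EDC·HCl, HOBt, MeNHOMe·HCl and i-Pr2NEt into (2E,3E)-2-[4-(benzyloxy)benzylidene]-N1,N4-dimethoxy-3-(4-methoxybenzylidene)-N1,N4-dimethylsuccinamide F3. Bromophenol 11 is protected (MOMCl, i-Pr2NEt, CH2Cl2) as 1,5-bis(benzyloxy)-2-bromo-3-(methoxymethoxy)benzene F4. F4 is lithiated (n-BuLi, THF, −78 °C) and added to F3, which should give (2E,3E)-1,4-bis[2,4-bis(benzyloxy)-6-(methoxymethoxy)phenyl]-2-[4-(benzyloxy)benzylidene]-3-(4-methoxybenzylidene)butane-1,4-dione F5. Mild acetal cleavage (HCl, MeOH, 0 °C) frees the two phenols, and the route is rejoined at 17.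

Step 4. Bromination may occur between the two benzyloxy groups (para to the hydroxyl) or twice, since every free ring position is activated by three oxygens. Fallback: starting from 10, isopropyl isocyanate and Et3N in CH2Cl2 give 3,5-bis(benzyloxy)phenyl isopropylcarbamate F6. Carbamate-directed ortho-lithiation (TMSOTf, TMEDA, Et2O; then n-BuLi, TMEDA, −78 °C; then TMSCl) should place silicon between the carbamate and a benzyloxy group, giving 3,5-bis(benzyloxy)-2-(trimethylsilyl)phenyl isopropylcarbamate F7. Cleavage of the carbamate with Et2NH and DBU in MeCN at 40 °C, followed by PhNTf2 in the same flask, comes back to the route at 14, so that 11 to 13 and steps 5 and 6 are bypassed.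

**Further compounds**

F1 | step 8 | (2R,3S,2''R,3''S)-5,7,5'',7''-tetrakis(benzyloxy)-2''-[4-(benzyloxy)phenyl]-2-(4-methoxyphenyl)-3,3''-bichromane-4,4''-dione | COc1ccc([C@@H]2Oc3cc(OCc4ccccc4)cc(OCc4ccccc4)c3C(=O)[C@H]2[C@@H]2C(=O)c3c(OCc4ccccc4)cc(OCc4ccccc4)cc3O[C@H]2c2ccc(OCc3ccccc3)cc2)cc1
F2 | step 8 | (2S,3R,2''R,3''S)-5,7,5'',7''-tetrakis(benzyloxy)-2''-[4-(benzyloxy)phenyl]-2-(4-methoxyphenyl)-3,3''-bichromane-4,4''-dione (racemic, one enantiomer drawn) | COc1ccc([C@H]2Oc3cc(OCc4ccccc4)cc(OCc4ccccc4)c3C(=O)[C@@H]2[C@@H]2C(=O)c3c(OCc4ccccc4)cc(OCc4ccccc4)cc3O[C@H]2c2ccc(OCc3ccccc3)cc2)cc1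
F3 | step 7 | (2E,3E)-2-[4-(benzyloxy)benzylidene]-N1,N4-dimethoxy-3-(4-methoxybenzylidene)-N1,N4-dimethylsuccinamide | COc1ccc(/C=C(C(=O)N(C)OC)\C(C(=O)N(C)OC)=C/c2ccc(OCc3ccccc3)cc2)cc1
F4 | step 7 | 1,5-bis(benzyloxy)-2-bromo-3-(methoxymethoxy)benzene | COCOc1cc(OCc2ccccc2)cc(OCc2ccccc2)c1Br
F5 | step 7 | (2E,3E)-1,4-bis[2,4-bis(benzyloxy)-6-(methoxymethoxy)phenyl]-2-[4-(benzyloxy)benzylidene]-3-(4-methoxybenzylidene)butane-1,4-dione | COc1ccc(/C=C(C(=O)c2c(OCOC)cc(OCc3ccccc3)cc2OCc2ccccc2)\C(C(=O)c2c(OCOC)cc(OCc3ccccc3)cc2OCc2ccccc2)=C/c2ccc(OCc3ccccc3)cc2)cc1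
F6 | step 4 | 3,5-bis(benzyloxy)phenyl isopropylcarbamate | CC(C)NC(=O)Oc1cc(OCc2ccccc2)cc(OCc2ccccc2)c1
F7 | step 4 | 3,5-bis(benzyloxy)-2-(trimethylsilyl)phenyl isopropylcarbamate | CC(C)NC(=O)Oc1cc(OCc2ccccc2)cc(OCc2ccccc2)c1[Si](C)(C)C
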